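(Readings and results were generated by integration with made-up constants; scatter was added.)

Time is what these set-ups trade in: two tanks, a dosed flask and a closed flask, charged alike.

| flask | G | L | X | remark | time |
|---|---|---|---|---|---|
| Monday's | 1 M | 1 equiv | 1 mol% | run made earlier |  |
| Friday's | 1 M | 1 equiv | 0.67 mol% | run made earlier |  |
| Tuesday's | 1 M | 1 equiv | 1.5 mol% | run made earlier |  |
| spring | 1.0 M | 1.00 equiv | 1 mol% | a single well-mixed tank run continuously and read at steady state, 50 min in it on average |  |
| summer | 1.0 M | 1.00 equiv | 1 mol% | a single well-mixed tank run continuously and read at steady state, 500 min in it on average |  |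
| noon | 1.0 M | 1.00 equiv (fed, over 40.0 min) | 1 mol% | all but L at the start; L goes in evenly over 40.0 min, the run ends at 50 min | 50 min |
| dusk | 1.0 M | 1.00 equiv | 1 mol% | everything together in a closed stirred flask, run for 50 min | 50 min |

- the set-up with the highest amount of D at the outlet or at the end, in percent of the G put in ("none" if the first two lie within 2 percentage points) (spring / summer / noon / dusk / none)
- amount of D at the outlet or at the end, in percent of the G put in, spring
- amount of D at the outlet or at the end, in percent of the G put in, summer
- amount of D at the outlet or at the end, in percent of the G put in, noon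
- amount of D at the outlet or at the end, in percent of the G put in, dusk

- the stated concentrations are those of everything mixed, before any reaction; amounts are the same in each set-up
- steps thought possible: G + X <-> Q; Q -> X + D; L + X <-> J; J -> X + Z; X <-> E
- the feed brings no volume worth counting
- the earlier runs were made in a closed, stirred flask

| run | time / min | D / % |
|---|---|---|
| Monday's | 4.00 | 5 |
| Monday's | 12.0 | 9 |
| Monday's | 25.0 | 14 |
| Monday's | 40.0 | 19 |
| Monday's | 50.0 | 25 |
| Friday's | 4.00 | 0 |
| Friday's | 12.0 | 3 |
| Friday's | 25.0 | 6 |
| Friday's | 40.0 | 15 |
| Friday's | 50.0 | 17 |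
| Tuesday's | 4.00 | 7 |
| Tuesday's | 8.00 | 11 |
| Tuesday's | 15.0 | 16 |
| Tuesday's | 25.0 | 22 |
| Tuesday's | 50.0 | 36 |

(each reading ± 2 percentage points)

I read the last line of each run. At 1 mol% of X, Monday holds 25% of D; at 0.67 mol%, Friday holds 17%; at 1.5 mol%, Tuesday holds 36%. Per unit of loading these are 25.0, 25.4 and 24.0, level within a scatter of 2 percentage points on each reading, so D at that time goes with the loading of X.

Counting all reacted G as D, Monday's last reading leaves 75.0% of G at 50.0 min, which gives a reading of T = 174 min, with that reading's scatter in it. T is the working time: on a pseudo-first-order view, the time in which the fraction of G left in the closed flask at this loading falls to 0.368 of itself.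

I solve a tank with mean residence time τ at both ends. Far below T, its D is about τ/T; far above T, the fraction of G left is about T/τ. The balance, G lost equals G left times τ/T, joins them: D is τ/T over one plus τ/T.

Summer holds G on average ten times as long as dusk's 50 min, and τ/T is 2.88, so I reckon 74.2%. Dusk repeats Monday's recipe, whose last reading is 25%, so summer is my pick, well above it. The runs hold L at 1 equiv, so T doesn't speak to noon.

The forecast gives spring 19% (15% to 24%), summer 75% (58% to 92%), noon 27% (20% to 42%) and dusk 23% (20% to 26%): “Summer clearly wins”. Its summer figure is higher than my 74.2%.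

    G + X ⇌ Q (K = 0.490 L mol⁻¹, k = 0.234 L mol⁻¹ s⁻¹)
    Q → X + D (k = 0.115 s⁻¹)
    L + X ⇌ J (K = 0.851 L mol⁻¹, k = 0.210 L mol⁻¹ s⁻¹)
    J → X + Z (k = 0.0508 s⁻¹)
    X ⇌ E (K = 2.90, k = 0.00673 s⁻¹)

The set-ups give 23.6% in spring, 76.6% in summer, 27.6% at noon and 26.2% at dusk, so summer leads. Beside T = 174 min, the half-lives of two of the catalyst's steps are short: 1.7 min for X going to E, forward step alone, and 0.10 min for Q making X + D alone. Spring's tank holds G on average as long as dusk's flask runs, 0.287 of T, where the join gives 22.3% and the outlet stands at 23.6%.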